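**Retrosynthetic overview**
- The γ-lactone (O6–C12) is closed last. The C12 methyl of a 7-isopropenyl-6-ol is oxidised at the allylic position, and the resulting 1,4-diol is lactonised oxidatively.
- Key disconnection: C6–C7. An intramolecular carbonyl-ene reaction closes the ten-membered ring C1–C10, sets C6 and C7, and creates C11=C13. It copies the C6–C7 closure and proton loss of farnesyl diphosphate to germacrene A.
- The feature used is the array C1=C2–C3(=O)–C4(C15)=C5–C6, with its Z-C4=C5 bond next to oxygenated C6. This array is a ring-opened 2-alkenyl-3-methylfuran, so the furan ring fixes the Z geometry and masks the C6 aldehyde.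
- The open-chain precursor is built from prenal (C7, C8, C11–C13), an acetone unit (C9, C10, C14), iodoform (C1) and 3-methylfurfural (C2–C6, C15). C8 is set by catalysis and C10 by 1,3-chelate control.
- Ring order: furan (sacrificed), then the ten-membered carbocycle, then the γ-lactone.

Key step: step 6

Remark: germacrane numbering is used throughout (ring C1–C10, C11–C13 on C7, C14 on C10, C15 on C4).

**Step 1**
Reactants: 1 3-methylbut-2-enal (prenal); 2 2-methoxypropene
Product: 4 (4R)-4-hydroxy-6-methylhept-5-en-2-one, via enol ether adduct 3 (not isolated)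
Conditions: chiral Ti(IV)/BINOL-derived tridentate imine/3,5-di-tert-butylsalicylic acid complex (5 mol %, antipode chosen for Re-face attack), 2 in excess, 0 °C to rt; then aq. oxalic acid, Et2O, 0 °C
Reagents that add atoms: water, O
Why: This is a catalytic enantioselective ene-type aldol addition of an acetone enol ether, in which the chiral Ti(IV) Lewis acid shields the Si face of the C8 aldehyde so that C9 adds to the Re face and sets (8R), and mild acid then hydrolyses the enol ether without ionising the allylic alcohol.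

**Step 2**
Reactants: 5 3-methylfuran-2-carbaldehyde; 6 iodoform
Product: 7 2-[(E)-2-iodoethenyl]-3-methylfuran
Conditions: CrCl2 (6 equiv), THF, 0 °C
Reagents that add atoms: none
Why: The Takai olefination of an aromatic aldehyde through a gem-dichromium species should give the (E)-alkenyl iodide and so fix the E geometry of C1=C2.

**Step 3**
Reactants: 4 (4R)-4-hydroxy-6-methylhept-5-en-2-one; 7 2-[(E)-2-iodoethenyl]-3-methylfuran
Product: 10 (1E,3R,5R)-3,7-dimethyl-1-(3-methylfuran-2-yl)octa-1,6-diene-3,5-diol, via alkenylmagnesium chloride 8 (not isolated), via chloromagnesium alkoxide 9 (not isolated)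
Conditions: 7, i-PrMgCl·LiCl (1.05 equiv), THF, −40 °C; separately 4, i-PrMgCl (1.0 equiv), CH2Cl2/THF, −78 °C; combine, −78 to −40 °C; aq. NH4Cl
Reagents that add atoms: none
Why: This is a chelation-controlled Grignard addition in which the six-membered Mg chelate of the β-alkoxide ketone is attacked on the face away from the C8 substituent, in the same sense as chelate-controlled hydride delivery, and because the incoming group is the main-chain carbon C1 the O8/O10 relation should be 1,3-anti, which is (10R).

**Step 4**
Reactants: 10 (1E,3R,5R)-3,7-dimethyl-1-(3-methylfuran-2-yl)octa-1,6-diene-3,5-diol; 11 tigloyl chloride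
Product: 12 (1E,3R,5R)-3-hydroxy-3,7-dimethyl-1-(3-methylfuran-2-yl)octa-1,6-dien-5-yl (E)-2-methylbut-2-enoate
Conditions: Et3N, DMAP (cat.), CH2Cl2, 0 °C
Reagents that add atoms: none
Why: DMAP-catalysed acylation takes the secondary C8 alcohol and leaves the hindered tertiary C10 alcohol, and the basic medium protects the acid-labile furylvinyl carbinol.

**Step 5**
Reactants: 12 (1E,3R,5R)-3-hydroxy-3,7-dimethyl-1-(3-methylfuran-2-yl)octa-1,6-dien-5-yl (E)-2-methylbut-2-enoate
Product: 13 (2Z,5E,7R,9R)-7-hydroxy-3,7,11-trimethyl-1,4-dioxododeca-2,5,10-trien-9-yl (E)-2-methylbut-2-enoate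
Conditions: NBS (1.05 equiv), NaHCO3, acetone/H2O 10:1, −20 °C, dark
Reagents that add atoms: water, O
Why: In this oxidative furan ring opening, bromonium attack at the free α-position C6 and water capture at C3 give a 2,5-dihydrofuran that collapses to the (Z)-4-oxo-2-enal, the electron-rich furan reacting well before the prenyl alkene and the ring dictating the Z-C4=C5 geometry.

**Step 6**
Reactants: 13 (2Z,5E,7R,9R)-7-hydroxy-3,7,11-trimethyl-1,4-dioxododeca-2,5,10-trien-9-yl (E)-2-methylbut-2-enoate
Product: 15 (1E,4Z,6R,7S,8R,10R)-6,10-dihydroxy-3-oxogermacra-1,4,11(13)-trien-8-yl (E)-2-methylbut-2-enoate, via C10 aluminium alkoxide 14 (not isolated)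
Conditions: Me2AlCl (3.5 equiv), CH2Cl2, syringe-pump addition of 13 to 1 mM, −78 to −30 °C; aq. Rochelle salt
Reagents that add atoms: none
Why: Proposed new method: Me2AlCl binds the least hindered carbonyl, the C6 aldehyde of the (Z)-4-oxo-2-enal, and the only nucleophilic alkene, C7=C11, attacks C6 through C7 while a hydrogen of the E-methyl group (C13) passes to O6, a type-I carbonyl-ene reaction that repeats the C6–C7 closure and proton loss of the germacrene biosynthesis. The closest known reactions are the Lewis-acid ene cyclisation of citronellal to isopulegol and the alkylaluminium-chloride-promoted ene macrocyclisations of ω-alkenyl aldehydes to 12- to 16-membered carbocycles, whereas a ten-membered closure onto a prenyl-type alkene has not been shown. The ten-membered ring C1–C10 closes in a 10-exo-trig mode at the alkene, helped by five sp2 ring atoms and by the Z-C4=C5 turn that holds C6 near C7. C7 is controlled by C8, because A(1,3) strain with the Z-methyl group (C12) puts H8 in the alkene plane, the tether carbon C9 then leaves anti to the forming bond, and C6 adds to the face syn to O8, which gives (7S), whereas attack on the other face forces a syn-pentane contact between C5 and C9. C6 is controlled by the chair-like six-centre array O6–C6–C7–C11–C13–H with C5 equatorial, which gives the 6,7-anti relation, (6R), required for the trans-lactone. The step needs activation of the aldehyde rather than the ketone or esters, ring closure rather than oligomerisation, and survival of the allylic tiglate and the Z-enal, and these rest on steric access to the aldehyde, pseudo-high dilution, low temperature and the proton-scavenging Al–CH3 bonds.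

**Step 7**
Reactants: 15 (1E,4Z,6R,7S,8R,10R)-6,10-dihydroxy-3-oxogermacra-1,4,11(13)-trien-8-yl (E)-2-methylbut-2-enoate
Product: 16 (1E,4Z,6R,7S,8R,10R)-6,10,12-trihydroxy-3-oxogermacra-1,4,11(13)-trien-8-yl (E)-2-methylbut-2-enoate
Conditions: SeO2 (0.3 equiv), t-BuOOH (2 equiv), CH2Cl2, 0 °C to rt
Reagents that add atoms: tert-butyl hydroperoxide, CC(C)(C)OO
Why: In this Riley allylic oxidation (ene reaction then [2,3] shift) C11=C13 is the only alkene not deactivated by a carbonyl group and the C12 methyl is its accessible allylic position, and any over-oxidised enal converges in step 8.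

**Step 8**
Reactants: 16 (1E,4Z,6R,7S,8R,10R)-6,10,12-trihydroxy-3-oxogermacra-1,4,11(13)-trien-8-yl (E)-2-methylbut-2-enoate
Product: 19 eupaheliangolide A, via hydroxy enal 17 (not isolated), via 12,6-lactol 18 (not isolated)
Conditions: TEMPO (0.2 equiv), PhI(OAc)2 (2.5 equiv), CH2Cl2, rt
Reagents that add atoms: none
Why: In this oxoammonium-mediated oxidative lactonisation of a 1,4-diol the primary allylic alcohol is oxidised first, only the free 6α-OH can form the lactol, and its oxidation gives the trans-fused α-methylene-γ-lactone without touching C6, C7, C8 or C10.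

**Compound list**

| No. | Name | SMILES | Role |
|---|---|---|---|
| 1 | 3-methylbut-2-enal | CC(C)=CC=O | starting material |
| 2 | 2-methoxypropene | C=C(C)OC | starting material |
| 3 | (4R)-2-methoxy-6-methylhepta-1,5-dien-4-ol | C=C(OC)C[C@@H](O)C=C(C)C | intermediate |
| 4 | (4R)-4-hydroxy-6-methylhept-5-en-2-one | CC(=O)C[C@@H](O)C=C(C)C | intermediate |
| 5 | 3-methylfuran-2-carbaldehyde | Cc1ccoc1C=O | starting material |
| 6 | iodoform | IC(I)I | starting material |
| 7 | 2-[(E)-2-iodoethenyl]-3-methylfuran | Cc1ccoc1/C=C/I | intermediate |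
| 8 | (E)-2-(3-methylfuran-2-yl)ethenylmagnesium chloride | Cc1ccoc1/C=C/[Mg]Cl | intermediate |
| 9 | chloromagnesium alkoxide of 4 | CC(=O)C[C@@H](O[Mg]Cl)C=C(C)C | intermediate |
| 10 | (1E,3R,5R)-3,7-dimethyl-1-(3-methylfuran-2-yl)octa-1,6-diene-3,5-diol | Cc1ccoc1/C=C/[C@](C)(O)C[C@@H](O)C=C(C)C | intermediate |
| 11 | tigloyl chloride, (E)-2-methylbut-2-enoyl chloride | C/C=C(\C)C(=O)Cl | starting material |
| 12 | C8 tiglate of 10 | Cc1ccoc1/C=C/[C@](C)(O)C[C@@H](OC(=O)/C(C)=C/C)C=C(C)C | intermediate |
| 13 | (2Z,5E,7R,9R)-7-hydroxy-3,7,11-trimethyl-1,4-dioxododeca-2,5,10-trien-9-yl tiglate | O=C/C=C(/C)C(=O)/C=C/[C@](C)(O)C[C@@H](OC(=O)/C(C)=C/C)C=C(C)C | intermediate |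
| 14 | chloro(methyl)aluminium C10 alkoxide of 13 | O=C/C=C(/C)C(=O)/C=C/[C@](C)(O[Al](C)Cl)C[C@@H](OC(=O)/C(C)=C/C)C=C(C)C | intermediate |
| 15 | (1E,4Z,6R,7S,8R,10R)-6,10-dihydroxy-3-oxogermacra-1,4,11(13)-trien-8-yl tiglate | O[C@@H]1/C=C(/C)C(=O)/C=C/[C@](C)(O)C[C@@H](OC(=O)/C(C)=C/C)[C@H]1C(C)=C | intermediate |
| 16 | 12-hydroxy derivative of 15 | O[C@@H]1/C=C(/C)C(=O)/C=C/[C@](C)(O)C[C@@H](OC(=O)/C(C)=C/C)[C@H]1C(=C)CO | intermediate |
| 17 | 12-oxo derivative of 15 (hydroxy enal) | O[C@@H]1/C=C(/C)C(=O)/C=C/[C@](C)(O)C[C@@H](OC(=O)/C(C)=C/C)[C@H]1C(=C)C=O | intermediate |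
| 18 | 12,6-lactol (C12 epimers) | C=C1C(O)O[C@@H]2/C=C(/C)C(=O)/C=C/[C@](C)(O)C[C@@H](OC(=O)/C(C)=C/C)[C@@H]12 | intermediate |
| 19 | eupaheliangolide A | C=C1C(=O)O[C@@H]2/C=C(/C)C(=O)/C=C/[C@](C)(O)C[C@@H](OC(=O)/C(C)=C/C)[C@@H]12 | target |

**Step count**
- Total: 8 steps.
- Longest linear sequence: 7 steps (1, 3, 4, 5, 6, 7, 8).

**Steps most likely to fail**

*Step 6.*
- What may go wrong: oligomerisation may outrun ring closure. The Lewis acid may ionise the allylic C8 ester or isomerise the Z-enal. Facial selectivity at C7 may be poor.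
- Fallback (known chemistry): the same bond is made with an allylmetal in place of the C–H ene reaction. It sets out from 10 and comes back at 19.
- 10 is silylated at O8 (TESCl, imidazole) to the triethylsilyl ether F1. A silyloxide resists the 1,4-elimination that an ester would suffer next to an allylmetal.
- The furan is opened as in step 5 to the oxoenal F2.
- Ene-type chlorination with HOCl (Ca(OCl)2, CO2, CH2Cl2/H2O) gives the allylic chloride F3.
- An intramolecular Nozaki–Hiyama allylation (CrCl2, THF/DMF, high dilution) closes C6–C7 through the γ-carbon in an anti-selective chair to the macrocycle F4.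
- The conditions of steps 7 and 8 then give the allylic alcohol F5 and the silylated lactone F6.
- HF·pyridine frees the 8-hydroxy lactone F7, and 11 with Et3N/DMAP converts it into 19.

*Step 7.*
- What may go wrong: the ene step of SeO2 may abstract H7 instead of a C12 hydrogen, the oxidation may stall, or the γ-hydroxy enones may degrade under the peroxide.
- Fallback: the oxygen transfer is replaced by chlorination and N-oxide oxidation. It sets out from 15 and comes back at 17.
- HOCl ene chlorination of the isopropenyl group (Ca(OCl)2, CO2) gives the primary allylic chloride F11.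
- N-methylmorpholine N-oxide (Ganem oxidation, MeCN, rt) converts F11 into the hydroxy enal 17, which enters step 8.

*Step 3.*
- What may go wrong: the chelate may be too loose for good 1,3-induction. Enolisation or retro-aldol cleavage of the magnesium aldolate may compete.
- Fallback: C10–C14 is formed instead of C10–C1, and C8 is inverted while the ester is installed. It sets out from 5 and 1 and comes back at 12.
- Claisen–Schmidt condensation of 5 with acetone gives the enone F8.
- A diisopinocampheylboron enolate aldol with 1 gives the (8S)-β-hydroxy enone F9.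
- Chelation-controlled addition of MeMgCl, in which the main chain is already on the ketone, gives the 1,3-syn diol F10, (8S,10R).
- A Mitsunobu esterification with tiglic acid (PPh3, DIAD, toluene, 0 °C) inverts C8 and gives 12 directly.

**Further compounds**
F1 | step 6 | C8 triethylsilyl ether of 10 | Cc1ccoc1/C=C/[C@](C)(O)C[C@@H](O[Si](CC)(CC)CC)C=C(C)C
F2 | step 6 | (Z)-4-oxo-2-enal with C8 triethylsilyl ether | O=C/C=C(/C)C(=O)/C=C/[C@](C)(O)C[C@@H](O[Si](CC)(CC)CC)C=C(C)C
F3 | step 6 | C7 allylic chloride of F2 (C7 epimers) | O=C/C=C(/C)C(=O)/C=C/[C@](C)(O)C[C@@H](O[Si](CC)(CC)CC)C(Cl)C(C)=C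
F4 | step 6 | 8-O-triethylsilyl analogue of 15 | O[C@@H]1/C=C(/C)C(=O)/C=C/[C@](C)(O)C[C@@H](O[Si](CC)(CC)CC)[C@H]1C(C)=C
F5 | step 6 | 8-O-triethylsilyl analogue of 16 | O[C@@H]1/C=C(/C)C(=O)/C=C/[C@](C)(O)C[C@@H](O[Si](CC)(CC)CC)[C@H]1C(=C)CO
F6 | step 6 | 8-O-triethylsilyl lactone | C=C1C(=O)O[C@@H]2/C=C(/C)C(=O)/C=C/[C@](C)(O)C[C@@H](O[Si](CC)(CC)CC)[C@@H]12
F7 | step 6 | 8-hydroxy lactone (8-desacyl target) | C=C1C(=O)O[C@@H]2/C=C(/C)C(=O)/C=C/[C@](C)(O)C[C@@H](O)[C@@H]12
F8 | step 3 | (E)-4-(3-methylfuran-2-yl)but-3-en-2-one | CC(=O)/C=C/c1occc1C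
F9 | step 3 | (1E,5S)-5-hydroxy-7-methyl-1-(3-methylfuran-2-yl)octa-1,6-dien-3-one | Cc1ccoc1/C=C/C(=O)C[C@H](O)C=C(C)C
F10 | step 3 | (1E,3R,5S)-3,7-dimethyl-1-(3-methylfuran-2-yl)octa-1,6-diene-3,5-diol | Cc1ccoc1/C=C/[C@](C)(O)C[C@H](O)C=C(C)C
F11 | step 7 | 12-chloro derivative of 15 | O[C@@H]1/C=C(/C)C(=O)/C=C/[C@](C)(O)C[C@@H](OC(=O)/C(C)=C/C)[C@H]1C(=C)CCl
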